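## Numbering of the compounds

1 5-propylresorcinol (divarinol) · 2 aryl iminium chloride from 1 (not isolated) · 3 2,4-dihydroxy-6-propylbenzaldehyde · 4 2-hydroxy-4-methoxy-6-propylbenzaldehyde · 5 2-(benzyloxy)-4-methoxy-6-propylbenzaldehyde · 6 2-(benzyloxy)-4-methoxy-6-propylbenzoic acid · 7 olivetol · 8 acid chloride of 6 (not isolated) · 9 olivetol monoester of 6 · 10 hydroxymethyl phenol from 9 (not isolated) · 11 salicylaldehyde depside · 12 benzyl-protected stenosporic acid · 13 stenosporic acid.

Remark on locants: ring A is the 2-hydroxy-4-methoxy-6-propylbenzoyl ring. Ring B is numbered as in the target from 9 onwards: C1 carries (or will carry) the carboxyl carbon, C2 the free hydroxyl, C4 the acyloxy group, C6 the pentyl chain.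

Assumption: 5-propylresorcinol 1 is bought, like its pentyl homologue 7. MeI, benzyl bromide, DMF and paraformaldehyde are treated as reagents.

## Analysis of the target

Stenosporic acid (13) is a para-depside: two benzene rings, A and B, joined by one aryl ester, with no further ring, no stereocentre and no double-bond geometry to set. Ring A is the acyl part, a 2-hydroxy-4-methoxy-6-propylbenzoyl group; ring B is a 2-hydroxy-6-pentylbenzoic acid that carries the ring A acyl group on O4. The sensitive groups are the aryl ester (cleaved by hydroxide, alkoxides and strong Lewis acids), the ring B carboxyl (a β-resorcylic acid that loses CO2 on heating or in strong acid) and the two free phenols, each hydrogen-bonded to a neighbouring carbonyl. The difficulty lies in telling apart four phenolic oxygens on two resorcinol rings (ring A: O2 free, O4 methylated; ring B: O2 free, O4 acylated) and in making an ester from a benzoic acid with both ortho positions occupied. The free salicylic acid of ring B should also exist as late and as briefly as possible. The plan rests on one feature: ring B without its carboxyl carbon is a monoester of olivetol (7), whose mirror plane makes the two hydroxyls equivalent, so monoacylation can give only one compound and needs no protecting group. The missing carbon belongs on C1 of ring B, ortho to the free hydroxyl on C2, para to the acyloxy group on C4 and next to the pentyl chain on C6, a position that the free phenol itself can direct a one-carbon electrophile to.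

## Retrosynthetic reasoning

**13 ⇒ 12.** The last bond cut is the O–CH2Ph bond on ring A O2. That oxygen must be masked while the acid is activated and while ring B is formylated, so that ring B O2 is the only free phenol. A benzyl ether is chosen because hydrogenolysis removes it under neutral conditions at room temperature, which neither the depside ester nor the decarboxylation-prone acid should notice.

**12 ⇒ 11.** The ring B carboxyl is traced back to the formyl group of 11. The aldehyde is the oxidation level a directed ortho-formylation delivers, and it keeps the fragile resorcylic acid out of the route until the last two steps. The forward reaction has to oxidize the hydrogen-bonded formyl group of 11 without touching the free phenol, the electron-rich rings or the ester.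

**11 ⇒ 9 (key disconnection).** The bond between ring B C1 and the formyl carbon is cut. This is the only C–C bond of ring B that is not already present in 7, and cutting it uncovers the monoester 9 of a symmetric diol. Cutting the ester bond first would leave the carboxyl on ring B and force a protecting group onto it. The forward reaction must place one carbon on C1 and not on C3 (between the two oxygens) or C5, and must leave the aryl ester intact.

**9 ⇒ 8 + 7.** The acyl C–O bond of the depside is cut, giving acid chloride 8 (from acid 6) and olivetol 7. Because both hydroxyls of 7 are equivalent, the forward reaction only has to stop at monoacylation, which an excess of the cheap diol secures.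

**6 ⇒ 5 ⇒ 4 ⇒ 3 ⇒ 1.** Ring A is simplified by functional-group changes on an intact ring: the acid 6 comes from aldehyde 5, the O–benzyl bond is cut to give 4, the O–methyl bond to give 3, and the formyl C–C bond to give 5-propylresorcinol 1. The formyl group of 3 does double duty. It is the future acyl carbon, and by hydrogen bonding to O2 it differentiates the two hydroxyls, so O4 can be methylated first and O2 benzylated second.

## Alternatives that were turned down

**Alternative 1:** Ring A is opened at its C1–C6 bond to a linear polyketide carried on the ring B oxygen, benzyl 2-hydroxy-6-pentyl-4-[(3,5,7-trioxodecanoyl)oxy]benzoate A1.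
- Key step: mild base lets chain C2 of A1 attack the C7 ketone; loss of water and enolization give benzyl 4-[(2,4-dihydroxy-6-propylbenzoyl)oxy]-2-hydroxy-6-pentylbenzoate A2.
- For: it follows the biosynthesis, it never has to esterify a 2,6-disubstituted benzoic acid, and ring B arrives complete, so there is no regiochemical question on ring B. On these two points it is stronger than the chosen route.
- Against: A1 is an aryl ester of a polyketo acid, and the aryloxide it would release, that of benzyl 2,4-dihydroxy-6-pentylbenzoate A3, is a good leaving group. Attack of the C5 enol oxygen on the ester carbonyl (pyrone formation) and Claisen-type attack of C6 on the same carbonyl both expel A3 and destroy the depside link, competing with the wanted aldol. Building the triketone chain of A1 on a phenol ester needs polyanion chemistry that the ester would hardly survive. A2 still needs selective methylation of ring A O4 beside two other phenols, then debenzylation.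
- Comparison: it is longer, and its key step has several exits that break the bond it is meant to keep. The chosen key step leaves every existing bond alone and has one selectivity question.

**Alternative 2:** Both bonds at the depside carbonyl are cut, giving 2-iodo-1,5-dimethoxy-3-propylbenzene A4, carbon monoxide A5 and the phenol A3.
- Key step: Pd(OAc)2 with Xantphos would join A4, A5 and A3 to benzyl 4-[(2,4-dimethoxy-6-propylbenzoyl)oxy]-2-hydroxy-6-pentylbenzoate A6, by oxidative addition of A4 to zerovalent palladium, insertion of A5 and capture of the aroyl–palladium species by the phenoxide of A3.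
- For: it is convergent, the ring A benzoic acid is never made, and the ring B carboxyl is in place from the start. On ring B regiochemistry it is stronger than the chosen route.
- Against: the aroyl–palladium intermediate from the di-ortho-substituted, electron-rich A4 is congested, and its capture by a weakly nucleophilic phenoxide is the slow step of such carbonylations, so reduction of the C–I bond of A4 can compete. A6 carries a methyl ether on ring A O2 where the target has a free hydroxyl. The route would therefore end with a Lewis-acid demethylation beside the depside carbonyl, which is its most fragile bond. Regioselective iodination to A4 and carboxylation plus benzylation to A3 make it no shorter, and A5 is a toxic gas to handle.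
- Comparison: the chosen route forms the ester by an ordinary acylation and finishes under neutral hydrogenolysis.

**Alternative 3:** The bond between the ester oxygen and ring B C4 is cut.
- Key step: Cu(OAc)2-mediated oxidative coupling of acid 6 with [3-(benzyloxy)-4-(benzyloxycarbonyl)-5-pentylphenyl]boronic acid A7 would give benzyl 2-(benzyloxy)-4-{[2-(benzyloxy)-4-methoxy-6-propylbenzoyl]oxy}-6-pentylbenzoate A8. One global hydrogenolysis of A8 would then give 13.
- For: the carboxylate reacts through oxygen, so the shielding of the acyl carbon does not matter. Ring B is fully substituted, and there is no statistical monoacylation. All three benzyl groups of A8 fall in one operation. On these points it is as strong as or stronger than the chosen route.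
- Against: A7 has to be made from A3 by triflation of O4, benzylation of O2 and borylation. A native oxygen is thrown away, replaced by boron and then brought back from the acid partner. O-Arylation of carboxylic acids is the least general form of this coupling, and protodeboronation and phenol formation from A7 compete with the formation of A8.
- Comparison: it shares acid 6 with the chosen route but adds about four steps of ring B handling before A8 is reached. The chosen route uses the oxygen that 7 already has.

Key step: step 6

## Route

Step 1
Reactants: 1 5-propylresorcinol (5-propylbenzene-1,3-diol)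
Product: 3 2,4-dihydroxy-6-propylbenzaldehyde, via iminium chloride 2 (not isolated)
Conditions: POCl3, DMF, 0 °C → rt; then ice/H2O, 50 °C
Reagents that add atoms: N,N-dimethylformamide, CN(C)C=O (formyl carbon); water, O (formyl oxygen)
Why: Vilsmeier–Haack formylation; the chloroiminium ion attacks the ring carbon of 1 that is ortho to one hydroxyl, para to the other and next to the propyl group, the usual site for 5-alkylresorcinols, and aqueous hydrolysis of iminium 2 (and of any aryl formate) should give 3.

Step 2
Reactants: 3 2,4-dihydroxy-6-propylbenzaldehyde
Product: 4 2-hydroxy-4-methoxy-6-propylbenzaldehyde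
Conditions: MeI (1.05 equiv), K2CO3 (1.1 equiv), acetone, rt → 40 °C
Reagents that add atoms: iodomethane, CI
Why: Williamson etherification; the 4-hydroxyl, para to the formyl group and not hydrogen-bonded, is the more acidic and the only exposed phenol, whereas the 2-hydroxyl is locked in a chelate with the carbonyl, so one equivalent of MeI should methylate O4 only.

Step 3
Reactants: 4 2-hydroxy-4-methoxy-6-propylbenzaldehyde
Product: 5 2-(benzyloxy)-4-methoxy-6-propylbenzaldehyde
Conditions: BnBr, K2CO3, DMF, 60 °C
Reagents that add atoms: benzyl bromide, BrCc1ccccc1
Why: Williamson etherification under more forcing conditions alkylates the remaining chelated phenol, which is the only nucleophilic site left.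

Step 4
Reactants: 5 2-(benzyloxy)-4-methoxy-6-propylbenzaldehyde
Product: 6 2-(benzyloxy)-4-methoxy-6-propylbenzoic acid
Conditions: NaClO2, NaH2PO4, 2-methyl-2-butene, t-BuOH/THF/H2O, rt
Reagents that add atoms: NaClO2 (sodium chlorite), [Na+].[O-]Cl=O
Why: Pinnick oxidation; chlorous acid adds to the aldehyde and fragments to the acid and hypochlorous acid, which 2-methyl-2-butene traps before it can chlorinate the electron-rich ring, and both ethers are inert.

Step 5
Reactants: 6 2-(benzyloxy)-4-methoxy-6-propylbenzoic acid, 7 olivetol (5-pentylbenzene-1,3-diol)
Product: 9 3-hydroxy-5-pentylphenyl 2-(benzyloxy)-4-methoxy-6-propylbenzoate, via acid chloride 8 (not isolated)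
Conditions: (COCl)2, cat. DMF, CH2Cl2, 0 °C → rt, evaporate; then 7 (4 equiv), Et3N, cat. DMAP, CH2Cl2, 0 °C → rt
Reagents that add atoms: none
Why: Acid chloride formation followed by DMAP-catalysed O-acylation; the electron-rich aroyl chloride reacts through an acylpyridinium or acylium-like species, so the two ortho groups slow the acylation but should not stop it. The symmetry of 7 allows only one monoester, its excess (recoverable) suppresses the diester, and the basic medium excludes C-acylation.

Step 6
Reactants: 9 3-hydroxy-5-pentylphenyl 2-(benzyloxy)-4-methoxy-6-propylbenzoate
Product: 11 4-formyl-3-hydroxy-5-pentylphenyl 2-(benzyloxy)-4-methoxy-6-propylbenzoate, via hydroxymethyl phenol 10 (not isolated)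
Conditions: MgCl2 (anhydrous, 2 equiv), Et3N (4 equiv), (CH2O)n (6 equiv), MeCN, reflux; then 1 M HCl, 0 °C
Reagents that add atoms: paraformaldehyde (reacting as formaldehyde), C=O
Why: Magnesium-mediated ortho-formylation of a phenol (Casnati–Skattebøl reaction), a known reaction type applied here to a new phenol. Et3N and MgCl2 turn the single free hydroxyl of 9 into a chloromagnesium phenoxide; formaldehyde released from paraformaldehyde binds the same divalent magnesium and is delivered through a six-membered chelate to an ortho carbon, and tautomerization of the dienone gives the magnesium salt of hydroxymethyl phenol 10. A second magnesium-bound formaldehyde then takes a hydride from the benzylic CH2 (Oppenauer-type transfer, giving methanol), leaving 11 as its chelated magnesium salt until the acid quench. The step closes no ring and creates no stereocentre; it forms only the bond from ring B C1 to the future carboxyl carbon. Chemoselectivity follows from the substrate: ring A has no free hydroxyl (O2 is benzylated), so magnesium can be anchored only on ring B O2, and the intramolecular delivery excludes the para carbon C5. The regioselectivity between the two ortho carbons is what has to hold: C1 is para to the acyloxy oxygen and next to the weakly donating pentyl chain, whereas C3 lies between two oxygens, feels the inductive pull of both and is flanked by the bulky 2,6-disubstituted aroyloxy group, and 3-oxygenated phenols generally formylate para to the second oxygen under these conditions. The depside ester should survive because the only bases are a tertiary amine and magnesium alkoxides and its acyl carbon is shielded by the benzyloxy and propyl groups, and the chelated, deactivated product should not be formylated a second time.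

Step 7
Reactants: 11 4-formyl-3-hydroxy-5-pentylphenyl 2-(benzyloxy)-4-methoxy-6-propylbenzoate
Product: 12 4-{[2-(benzyloxy)-4-methoxy-6-propylbenzoyl]oxy}-2-hydroxy-6-pentylbenzoic acid
Conditions: NaClO2, NaH2PO4, 2-methyl-2-butene (large excess), t-BuOH/THF/H2O, 0 °C → rt
Reagents that add atoms: NaClO2 (sodium chlorite), [Na+].[O-]Cl=O
Why: Pinnick oxidation, which tolerates free phenols when the hypochlorous acid is scavenged; the weakly acidic buffer leaves the aryl ester and the benzyl ether untouched, and working at or below room temperature should keep the new salicylic acid from decarboxylating.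

Step 8
Reactants: 12 4-{[2-(benzyloxy)-4-methoxy-6-propylbenzoyl]oxy}-2-hydroxy-6-pentylbenzoic acid
Product: 13 stenosporic acid (2-hydroxy-4-[(2-hydroxy-4-methoxy-6-propylbenzoyl)oxy]-6-pentylbenzoic acid)
Conditions: H2 (1 atm), 10% Pd/C, EtOAc, rt
Reagents that add atoms: none
Why: Catalytic hydrogenolysis of the benzyl aryl ether; the neutral conditions at room temperature should leave the depside ester, the carboxylic acid and both arenes unchanged.

## Compound list

1 | 5-propylresorcinol (5-propylbenzene-1,3-diol, divarinol) | CCCc1cc(O)cc(O)c1 | starting material
2 | [(2,4-dihydroxy-6-propylphenyl)methylidene]dimethylazanium chloride | CCCc1cc(O)cc(O)c1C=[N+](C)C.[Cl-] | intermediate (not isolated)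
3 | 2,4-dihydroxy-6-propylbenzaldehyde | CCCc1cc(O)cc(O)c1C=O | intermediate
4 | 2-hydroxy-4-methoxy-6-propylbenzaldehyde | CCCc1cc(OC)cc(O)c1C=O | intermediate
5 | 2-(benzyloxy)-4-methoxy-6-propylbenzaldehyde | CCCc1cc(OC)cc(OCc2ccccc2)c1C=O | intermediate
6 | 2-(benzyloxy)-4-methoxy-6-propylbenzoic acid | CCCc1cc(OC)cc(OCc2ccccc2)c1C(=O)O | intermediate
7 | olivetol (5-pentylbenzene-1,3-diol) | CCCCCc1cc(O)cc(O)c1 | starting material
8 | 2-(benzyloxy)-4-methoxy-6-propylbenzoyl chloride | CCCc1cc(OC)cc(OCc2ccccc2)c1C(Cl)=O | intermediate (not isolated)
9 | 3-hydroxy-5-pentylphenyl 2-(benzyloxy)-4-methoxy-6-propylbenzoate | CCCCCc1cc(O)cc(OC(=O)c2c(OCc3ccccc3)cc(OC)cc2CCC)c1 | intermediate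
10 | 3-hydroxy-4-(hydroxymethyl)-5-pentylphenyl 2-(benzyloxy)-4-methoxy-6-propylbenzoate (formed as its magnesium salt) | CCCCCc1cc(OC(=O)c2c(OCc3ccccc3)cc(OC)cc2CCC)cc(O)c1CO | intermediate (not isolated)
11 | 4-formyl-3-hydroxy-5-pentylphenyl 2-(benzyloxy)-4-methoxy-6-propylbenzoate | CCCCCc1cc(OC(=O)c2c(OCc3ccccc3)cc(OC)cc2CCC)cc(O)c1C=O | intermediate
12 | 4-{[2-(benzyloxy)-4-methoxy-6-propylbenzoyl]oxy}-2-hydroxy-6-pentylbenzoic acid | CCCCCc1cc(OC(=O)c2c(OCc3ccccc3)cc(OC)cc2CCC)cc(O)c1C(=O)O | intermediate
13 | stenosporic acid | CCCCCc1cc(OC(=O)c2c(O)cc(OC)cc2CCC)cc(O)c1C(=O)O | target

## Step count and least certain steps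

Total: 8 steps. Longest linear sequence: 8 steps (1 → 13); olivetol 7 enters unmodified in step 5.

**Step 6 (key step).** The most likely failure is delivery of formaldehyde to the other ortho carbon, C3 between the two oxygens, which would give the regioisomeric aldehyde. Two further risks are condensation of the hydroxymethyl intermediate with a second phenol to diarylmethanes, and slow acyl transfer from the depside ester to magnesium methoxide during prolonged heating. Fallback: the one-carbon unit is put on olivetol before the ester is made, where the regiochemistry is that of step 1. Vilsmeier–Haack formylation of 7 (POCl3, DMF, then water) should give, through the aryl iminium chloride F1, 2,4-dihydroxy-6-pentylbenzaldehyde F2. Its 4-hydroxyl, the more acidic and the only one not chelated to the formyl group, is then acylated with acid chloride 8 (Et3N, cat. DMAP, CH2Cl2, 0 °C). This sets out from 7 and 8 and comes back to the route at 11.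

**Step 5.** Double acylation of olivetol and incomplete consumption of the hindered acid chloride would both cost ring A material. Fallback: olivetol is desymmetrized first. Monosilylation of 7 (TBSCl, imidazole, DMF; statistical, but on the cheap component) gives 3-[(tert-butyldimethylsilyl)oxy]-5-pentylphenol F3. F3 is acylated with one equivalent of 8 to give 3-[(tert-butyldimethylsilyl)oxy]-5-pentylphenyl 2-(benzyloxy)-4-methoxy-6-propylbenzoate F4. The aryl silyl ether is then cleaved with TBAF buffered by AcOH in THF at 0 °C. This sets out from 7 and 8 and comes back at 9.

**Step 7.** Electrophilic chlorination of ring B by hypochlorous acid at C5, para to the free phenol, may outrun the scavenger, and the hydrogen-bonded aldehyde may oxidize slowly. Fallback: the phenol is masked first. Benzylation of 11 (BnBr, K2CO3, DMF) gives 3-(benzyloxy)-4-formyl-5-pentylphenyl 2-(benzyloxy)-4-methoxy-6-propylbenzoate F5. Pinnick oxidation of this non-chelated, less activated aldehyde gives 2-(benzyloxy)-4-{[2-(benzyloxy)-4-methoxy-6-propylbenzoyl]oxy}-6-pentylbenzoic acid F6. Hydrogenolysis over Pd/C then removes both benzyl ethers. This sets out from 11 and comes back at 13.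

**Step 2.** Over-alkylation, that is methylation of the chelated hydroxyl as well, or incomplete conversion would give mixtures of mono- and dimethyl ethers. Fallback: selectivity is obtained by cleavage instead of alkylation. Exhaustive methylation of 3 (excess MeI, K2CO3, DMF) gives 2,4-dimethoxy-6-propylbenzaldehyde F7. BCl3 in CH2Cl2 (−78 → 0 °C) then removes only the methyl group ortho to the carbonyl, through a boron chelate. This sets out from 3 and comes back at 4.

## Further compounds

F1 | step 6 | [(2,4-dihydroxy-6-pentylphenyl)methylidene]dimethylazanium chloride | CCCCCc1cc(O)cc(O)c1C=[N+](C)C.[Cl-]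
F2 | step 6 | 2,4-dihydroxy-6-pentylbenzaldehyde | CCCCCc1cc(O)cc(O)c1C=O
F3 | step 5 | 3-[(tert-butyldimethylsilyl)oxy]-5-pentylphenol | CCCCCc1cc(O)cc(O[Si](C)(C)C(C)(C)C)c1
F4 | step 5 | 3-[(tert-butyldimethylsilyl)oxy]-5-pentylphenyl 2-(benzyloxy)-4-methoxy-6-propylbenzoate | CCCCCc1cc(O[Si](C)(C)C(C)(C)C)cc(OC(=O)c2c(OCc3ccccc3)cc(OC)cc2CCC)c1
F5 | step 7 | 3-(benzyloxy)-4-formyl-5-pentylphenyl 2-(benzyloxy)-4-methoxy-6-propylbenzoate | CCCCCc1cc(OC(=O)c2c(OCc3ccccc3)cc(OC)cc2CCC)cc(OCc2ccccc2)c1C=O
F6 | step 7 | 2-(benzyloxy)-4-{[2-(benzyloxy)-4-methoxy-6-propylbenzoyl]oxy}-6-pentylbenzoic acid | CCCCCc1cc(OC(=O)c2c(OCc3ccccc3)cc(OC)cc2CCC)cc(OCc2ccccc2)c1C(=O)O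
F7 | step 2 | 2,4-dimethoxy-6-propylbenzaldehyde | CCCc1cc(OC)cc(OC)c1C=O
A1 | alternative 1 | benzyl 2-hydroxy-6-pentyl-4-[(3,5,7-trioxodecanoyl)oxy]benzoate | CCCCCc1cc(OC(=O)CC(=O)CC(=O)CC(=O)CCC)cc(O)c1C(=O)OCc1ccccc1
A2 | alternative 1 | benzyl 4-[(2,4-dihydroxy-6-propylbenzoyl)oxy]-2-hydroxy-6-pentylbenzoate | CCCCCc1cc(OC(=O)c2c(O)cc(O)cc2CCC)cc(O)c1C(=O)OCc1ccccc1
A3 | alternative 1 | benzyl 2,4-dihydroxy-6-pentylbenzoate | CCCCCc1cc(O)cc(O)c1C(=O)OCc1ccccc1
A4 | alternative 2 | 2-iodo-1,5-dimethoxy-3-propylbenzene | CCCc1cc(OC)cc(OC)c1I
A5 | alternative 2 | carbon monoxide | [C-]#[O+]
A6 | alternative 2 | benzyl 4-[(2,4-dimethoxy-6-propylbenzoyl)oxy]-2-hydroxy-6-pentylbenzoate | CCCCCc1cc(OC(=O)c2c(OC)cc(OC)cc2CCC)cc(O)c1C(=O)OCc1ccccc1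
A7 | alternative 3 | [3-(benzyloxy)-4-(benzyloxycarbonyl)-5-pentylphenyl]boronic acid | CCCCCc1cc(B(O)O)cc(OCc2ccccc2)c1C(=O)OCc1ccccc1
A8 | alternative 3 | benzyl 2-(benzyloxy)-4-{[2-(benzyloxy)-4-methoxy-6-propylbenzoyl]oxy}-6-pentylbenzoate | CCCCCc1cc(OC(=O)c2c(OCc3ccccc3)cc(OC)cc2CCC)cc(OCc2ccccc2)c1C(=O)OCc1ccccc1
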